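The carbocycle (C1 heptenyl-bearing, C2 CH2OH-bearing, C3, C4, C5 side-chain carbon, C6) is cut into a 2-pyrone diene (C1–C4) and a cis enol ether (C5=C6). C4–OH and the first heptenyl carbon on C1 are the two ends of a pyrone lactone bridge; C6–OH and the CH2–CH of the C5 side chain are a 2-methoxy-2,3-dihydrofuran. One copper-catalysed inverse-electron-demand Diels–Alder reaction of a butenolide-fused, doubly acylated 2-pyrone with this dienophile forms C1–C6 and C4–C5 and sets C4, C5 and C6. Face-selective epoxidation and a methoxide cascade then give C3–OH and C1=C2; two olefinations finish the chains.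

Key step: step 4

Remark: the locants C1–C6 defined above are used for the carbocycle in every intermediate.
Assumption: the (S,S) ligand is taken to shield the pyrone face that leads to the enantiomer drawn; if the sense of induction proves opposite, the (R,R) ligand is used with no other change.
Remark: 8 is racemic, and the acetal carbon of 9–13 and 19 and the lactol carbons of 14 and 20 are unassigned mixtures; these centres are destroyed in steps 11 and 13.

Step 1
Reactants: 1 1-(tert-butyldimethylsilyloxy)propan-2-one; 2 dimethyl malonate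
Product: 3 dimethyl 2-[1-(tert-butyldimethylsilyloxy)propan-2-ylidene]propanedioate
Conditions: TiCl4, pyridine, THF, 0 °C to rt
Reagents that add atoms: none
Why: Knoevenagel condensation of a malonate with a ketone under TiCl4/pyridine activation; the symmetrical malonate leaves no E/Z question.

Step 2
Reactants: 3; 4 N,N-dimethylformamide dimethyl acetal
Product: 6 1H-furo[3,4-c]pyran-3,4-dione, via dienamine 5 (not isolated)
Conditions: 4 (1.5 equiv), PhMe, 90 °C; evaporate; then 2 M aq. HCl, THF, rt to 40 °C
Reagents that add atoms: water, O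
Why: Vinylogous aminomethylenation of the unhindered γ-methyl group, then acid hydrolysis of the enamine with lactonisation of the enol onto the cis ester (2-pyrone synthesis), while the acid removes the silyl group and the freed CH2OH closes the butenolide onto the second ester.

Step 3
Reactants: 7 2,5-dimethoxytetrahydrofuran (cis/trans mixture)
Product: 8 2-methoxy-2,3-dihydrofuran (racemic)
Conditions: Me3SiOTf (1.0 equiv), iPr2NEt (1.2 equiv), CH2Cl2, −40 to 0 °C; distil from K2CO3
Reagents that add atoms: none
Why: Silyl-triflate/amine conversion of an acetal into an enol ether (oxocarbenium formation, then deprotonation); one equivalent of silyl triflate should stop at the mono-elimination because the enol-ether oxygen of 8 stabilises a second oxocarbenium ion less well.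

Step 4
Reactants: 6 1H-furo[3,4-c]pyran-3,4-dione; 8 2-methoxy-2,3-dihydrofuran
Product: 9 endo cycloadduct (bridging lactone C1–CO–O–C4; γ-lactone C1–CO–O–CH2–C2; C2=C3 alkene; 2-methoxytetrahydrofuran cis-fused at C5–C6 with its ring O on C6 and anti to the bridge)
Conditions: Cu(OTf)2 (10 mol %), (S,S)-tBu-BOX (11 mol %), 4 Å molecular sieves, CH2Cl2, −40 to −20 °C; 8 in threefold excess
Reagents that add atoms: none
Why: Two-point binding of the two carbonyl oxygens on the future C1 to Cu(tBu-BOX)(OTf)2 lowers the diene LUMO, and the enol ether adds in an asynchronous inverse-electron-demand [4+2] cycloaddition in which its nucleophilic β-carbon (future C5) bonds to the electrophilic oxygen-bearing pyrone terminus (future C4) and its O-bearing carbon (future C6) closes onto the malonate-like terminus (future C1). The closest known reaction type is the chiral copper–bis(oxazoline)-catalysed inverse-electron-demand Diels–Alder reaction of 3-carboalkoxy-2-pyrones with enol ethers. The one ring closed is the carbocycle C1–C6, by a suprafacial [4+2] cycloaddition that leaves the pyrone lactone as the O–CO bridge of a 2-oxabicyclo[2.2.2]octene. C1 and C4 are set by the ligand, which blocks one face of the flat chelated pyrone; C5 and C6 are cis because the dienophile double bond is locked Z in its ring, and they lie anti to the bridge because of the endo transition state. The step needs regio-, endo- and face-selectivity and a clean cycloaddition in place of acid-induced loss of methanol from 8: the first is secured by the polarity match, the second and third by secondary overlap and the chelate, the last by low temperature, sieves and excess 8, whose better-matched enantiomer reacts faster.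

Step 5
Reactants: 9 endo cycloadduct
Product: 10 C2–C3 epoxide of 9 (oxirane oxygen syn to the lactone bridge)
Conditions: methyl(trifluoromethyl)dioxirane (1.3 equiv), CH2Cl2, −20 to 0 °C
Reagents that add atoms: methyl(trifluoromethyl)dioxirane, CC1(OO1)C(F)(F)F
Why: Dioxirane epoxidation of the electron-poor trisubstituted alkene; the endo tetrahydrofuran ring shields the alkene face turned towards C5–C6, so oxygen arrives from the side of the lactone bridge and the C3–O bond is cis to C4–O as in the target.

Step 6
Reactants: 10 epoxide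
Product: 12 butenolide diol (furanone fused at C1–C2; C3–OH and C4–OH cis), via epoxy lactone ester 11 (not isolated)
Conditions: NaOMe (3 equiv), MeOH, −20 °C to rt; then AcOH
Reagents that add atoms: none
Why: Methoxide opens the strained bridging lactone (freeing C4–OH), then cleaves the non-enolisable 1,3-dicarbonyl at C1 by retro-Claisen attack coupled to E1cB/Grob-type opening of the β,γ-epoxide (giving C1=C2 and C3–OH, one carbonyl leaving as dimethyl carbonate), and the C2–CH2O– recloses onto the surviving C1 carboxyl to the butenolide; the C6 acetal oxygen is too poor a leaving group to compete with the epoxide.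

Step 7
Reactants: 12 butenolide diol
Product: 13 3,4-bis(triethylsilyl) ether of 12
Conditions: Et3SiCl (2.5 equiv), imidazole, DMAP (cat.), DMF, rt
Reagents that add atoms: chlorotriethylsilane, CC[Si](Cl)(CC)CC
Why: Standard silylation of the two secondary alcohols, so that no free hydroxyl group other than the lactol meets the strong base of step 11.

Step 8
Reactants: 13 bis(silyl) butenolide
Product: 14 lactol (2,5-dihydrofuran-2-ol fused at C1–C2)
Conditions: iBu2AlH (1.2 equiv), CH2Cl2, −78 °C; aq. KNaC4H4O6 (tartrate) work-up; used crude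
Reagents that add atoms: none
Why: Half-reduction of an α,β-unsaturated γ-lactone to its lactol at −78 °C (the aluminium hemiacetal is stable until work-up); the lactol is at once the C1 aldehyde and a masked C2–CH2OH.

Step 9
Reactants: 15 1-phenyl-1H-tetrazole-5-thiol; 16 1-bromohexane
Product: 17 5-(hexylsulfanyl)-1-phenyl-1H-tetrazole
Conditions: K2CO3, acetone, rt
Reagents that add atoms: none
Why: SN2 S-alkylation of the thiolate by a primary bromide.

Step 10
Reactants: 17 5-(hexylsulfanyl)-1-phenyl-1H-tetrazole
Product: 18 5-(hexylsulfonyl)-1-phenyl-1H-tetrazole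
Conditions: H2O2 (30 % aq.), (NH4)6Mo7O24·4H2O (10 mol %), EtOH, 0 °C to rt
Reagents that add atoms: hydrogen peroxide, OO
Why: Molybdate-catalysed oxidation of a sulfide to the sulfone.

Step 11
Reactants: 14 lactol; 18 5-(hexylsulfonyl)-1-phenyl-1H-tetrazole
Product: 19 diene alcohol (C1 (E)-hept-1-enyl; C2 CH2OH; C3 and C4 OSiEt3; 2-methoxytetrahydrofuran at C5–C6)
Conditions: KN(SiMe3)2 (3.2 equiv) added to 14 and a twofold excess of 18, DME, −60 °C to rt; aq. NH4Cl
Reagents that add atoms: none
Why: Julia–Kocienski olefination: the potassium lactolate opens to the γ-alkoxy enal, the metalated sulfone adds, and Smiles rearrangement with loss of SO2 and the tetrazolone should give the (E)-alkene expected for phenyltetrazolyl sulfones with a potassium base in DME, releasing C2–CH2OH at the same time.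

Step 12
Reactants: 19 diene alcohol
Product: 20 lactol tetraol (free C3–OH and C4–OH; acetal hydrolysed to the lactol)
Conditions: AcOH/THF/H2O (3:1:1), rt to 35 °C; used crude
Reagents that add atoms: water, O
Why: Mild aqueous acid cleaves both triethylsilyl ethers and hydrolyses the 2-deoxyfuranoside-type methyl acetal through an oxocarbenium ion at the acetal carbon, so no ring stereocentre is touched.

Step 13
Reactants: 20 lactol tetraol; 21 ethyl 2-(triphenylphosphoranylidene)propanoate
Product: 22 ethyl ester of the target
Conditions: THF, 55 °C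
Reagents that add atoms: none
Why: Wittig olefination of the open-chain aldehyde form of the lactol with a stabilised α-methyl ylide, which should give the (E)-trisubstituted enoate, tolerates free hydroxyl groups and frees C6–OH.

Step 14
Reactants: 22 ethyl ester
Product: 23 pestallic acid P
Conditions: LiOH·H2O (3 equiv), THF/MeOH/H2O (3:1:1), 0 °C to rt; then 0.5 M HCl to pH 3–4
Reagents that add atoms: lithium hydroxide, [Li+].[OH-]
Why: Saponification of the ethyl ester (acyl–oxygen cleavage); acidification only to pH 3–4 avoids ionisation of the allylic alcohols.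

Compound list
1 | 1-(tert-butyldimethylsilyloxy)propan-2-one | CC(=O)CO[Si](C)(C)C(C)(C)C | starting material
2 | dimethyl malonate | COC(=O)CC(=O)OC | starting material
3 | dimethyl 2-[1-(tert-butyldimethylsilyloxy)propan-2-ylidene]propanedioate | COC(=O)C(C(=O)OC)=C(C)CO[Si](C)(C)C(C)(C)C | intermediate
4 | N,N-dimethylformamide dimethyl acetal | COC(OC)N(C)C | starting material
5 | dimethyl 2-[(3E)-1-(tert-butyldimethylsilyloxy)-4-(dimethylamino)but-3-en-2-ylidene]propanedioate | COC(=O)C(C(=O)OC)=C(CO[Si](C)(C)C(C)(C)C)/C=C/N(C)C | intermediate (not isolated)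
6 | 1H-furo[3,4-c]pyran-3,4-dione (2-pyrone with a butenolide fused across its C3–C4 bond) | O=C1OCC2=C1C(=O)OC=C2 | intermediate
7 | 2,5-dimethoxytetrahydrofuran (cis/trans mixture) | COC1CCC(OC)O1 | starting material
8 | 2-methoxy-2,3-dihydrofuran (racemic) | COC1CC=CO1 | intermediate
9 | endo cycloadduct: 2-oxabicyclo[2.2.2]oct-7-en-3-one whose bridgehead C1 also carries a γ-lactone carbonyl closed onto OCH2 at C2; bridge oxygen on C4; C2=C3 alkene; 2-methoxytetrahydrofuran cis-fused at C5–C6 (ring O on C6) anti to the bridge | O=C1OCC2=C[C@H]3OC(=O)[C@@]12[C@H]1OC(OC)C[C@H]13 | intermediate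
10 | C2–C3 epoxide of 9, oxirane oxygen syn to the lactone bridge | O=C1OC[C@@]23O[C@H]3[C@H]4OC(=O)[C@@]12[C@H]1OC(OC)C[C@H]14 | intermediate
11 | ring-opened ester: C1 carries CO2Me and the γ-lactone carbonyl; C2–C3 epoxide; free C4–OH | O=C1OC[C@@]23O[C@H]3[C@@H](O)[C@@H]4CC(OC)O[C@@H]4[C@]12C(=O)OC | intermediate (not isolated)
12 | butenolide diol: furan-2(5H)-one fused at C1–C2 (C=O on C1, OCH2 on C2); C3–OH and C4–OH cis to each other and anti to the tetrahydrofuran; 2-methoxytetrahydrofuran cis-fused at C5–C6 | O=C1OCC2=C1[C@H]1OC(OC)C[C@H]1[C@H](O)[C@@H]2O | intermediate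
13 | 3,4-bis(triethylsilyl) ether of 12 | O=C1OCC2=C1[C@H]1OC(OC)C[C@H]1[C@H](O[Si](CC)(CC)CC)[C@@H]2O[Si](CC)(CC)CC | intermediate
14 | lactol from 13 (butenolide C=O reduced to CH–OH) | OC1OCC2=C1[C@H]1OC(OC)C[C@H]1[C@H](O[Si](CC)(CC)CC)[C@@H]2O[Si](CC)(CC)CC | intermediate
15 | 1-phenyl-1H-tetrazole-5-thiol | SC1=NN=NN1c1ccccc1 | starting material
16 | 1-bromohexane | CCCCCCBr | starting material
17 | 5-(hexylsulfanyl)-1-phenyl-1H-tetrazole | CCCCCCSC1=NN=NN1c1ccccc1 | intermediate
18 | 5-(hexylsulfonyl)-1-phenyl-1H-tetrazole | CCCCCCS(=O)(=O)C1=NN=NN1c1ccccc1 | intermediate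
19 | diene alcohol: C1 (E)-hept-1-enyl; C2 CH2OH; C3 and C4 OSiEt3; 2-methoxytetrahydrofuran cis-fused at C5–C6 | CCCCC/C=C/C1=C(CO)[C@@H](O[Si](CC)(CC)CC)[C@@H](O[Si](CC)(CC)CC)[C@@H]2CC(OC)O[C@H]12 | intermediate
20 | lactol tetraol: as 19 with free C3–OH and C4–OH and a tetrahydrofuran-2-ol in place of the methyl acetal | CCCCC/C=C/C1=C(CO)[C@@H](O)[C@@H](O)[C@@H]2CC(O)O[C@H]12 | intermediate
21 | ethyl 2-(triphenylphosphoranylidene)propanoate | CCOC(=O)C(C)=P(c1ccccc1)(c1ccccc1)c1ccccc1 | starting material
22 | ethyl (E)-4-[(1R,2S,5R,6S)-3-[(E)-hept-1-enyl]-2,5,6-trihydroxy-4-(hydroxymethyl)cyclohex-3-en-1-yl]-2-methylbut-2-enoate | CCCCC/C=C/C1=C(CO)[C@@H](O)[C@@H](O)[C@H](C/C=C(\C)C(=O)OCC)[C@@H]1O | intermediate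
23 | pestallic acid P, (E)-4-[(1R,2S,5R,6S)-3-[(E)-hept-1-enyl]-2,5,6-trihydroxy-4-(hydroxymethyl)cyclohex-3-en-1-yl]-2-methylbut-2-enoic acid | CCCCC/C=C/C1=C(CO)[C@@H](O)[C@@H](O)[C@H](C/C=C(\C)C(=O)O)[C@@H]1O | target

Total step count: 14. Longest linear sequence: 11 steps (1, 2, 4, 5, 6, 7, 8, 11, 12, 13, 14).

Steps most likely to fail

Step 4. The rigid bis-lactone may bind copper through one carbonyl only, because its two oxygens are held further apart than in a freely rotating ester. Face discrimination would then be eroded and the uncatalysed background reaction could compete; the Lewis acid may also strip methanol from 8 to give furan. The fallback sets out from 3 and returns at 12. Compound 3 is condensed with 4 as in step 2, but the dienamine is cyclised in buffered aqueous AcOH/NaOAc at rt so that the silyl ether survives. This should give methyl 4-[(tert-butyldimethylsilyloxy)methyl]-2-oxo-2H-pyran-3-carboxylate F1, whose freely rotating ester forms the usual six-membered chelate. The amine-buffered lanthanide system Yb(OTf)3/1,1'-bi-2-naphthol/iPr2NEt, using the binaphthol enantiomer that gives the product drawn, then joins F1 and 8 to the silyloxymethyl cycloadduct F2, and methyl(trifluoromethyl)dioxirane gives the epoxide F3. NaOMe/MeOH opens the bridge and cleaves the malonate with epoxide opening to the silyloxymethyl enoate diol F4. HCl in MeOH then removes the silyl group so that the butenolide closes to 12.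

Step 6. The cascade may stall at 11 or at its ring-opened malonate, and prolonged contact of 12 with methoxide may cause β-elimination of the C6 oxygen from the butenolide dienolate. The fallback sets out from 10 and returns at 12. LiOH in aqueous THF at 0 °C saponifies both lactones to the epoxy malonic acid F5, present as its dilithium salt. On warming to rt the carboxylate that stands anti to the C2–O oxirane bond should be lost as CO2 with epoxide opening (decarboxylative Grob fragmentation). Acidification to pH 4 then closes the butenolide to 12.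

Step 11. Ring opening of the lactolate may be slow, the E/Z ratio may erode with a conjugated aldehyde, and 14 may dehydrate to a furan before it reacts. The fallback sets out from 13 and returns at 20. AlMe3/MeNH(OMe)·HCl opens the butenolide to the hydroxy Weinreb amide F6, and Et3SiCl/imidazole gives the tris(silyl) amide F7. iBu2AlH then delivers the free enal F8, an ordinary aldehyde substrate for the Julia–Kocienski reaction with 18, which should give the tris(silyl) diene F9. The conditions of step 12 convert F9 into 20.

Further compounds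
F1 | step 4 | methyl 4-[(tert-butyldimethylsilyloxy)methyl]-2-oxo-2H-pyran-3-carboxylate | COC(=O)C1=C(CO[Si](C)(C)C(C)(C)C)C=COC1=O
F2 | step 4 | silyloxymethyl cycloadduct (bridging lactone C1–CO–O–C4, CO2Me on C1, CH2OSi on C2, C2=C3, endo 2-methoxytetrahydrofuran at C5–C6) | COC(=O)[C@@]12C(CO[Si](C)(C)C(C)(C)C)=C[C@@H](OC1=O)[C@@H]1CC(OC)O[C@@H]12
F3 | step 4 | C2–C3 epoxide of F2, oxirane oxygen syn to the lactone bridge | COC(=O)[C@@]12[C@@]3(CO[Si](C)(C)C(C)(C)C)O[C@H]3[C@@H](OC1=O)[C@@H]1CC(OC)O[C@@H]12
F4 | step 4 | silyloxymethyl enoate diol (C1 CO2Me, C2 CH2OSi, C3–OH, C4–OH, 2-methoxytetrahydrofuran at C5–C6) | COC(=O)C1=C(CO[Si](C)(C)C(C)(C)C)[C@@H](O)[C@@H](O)[C@@H]2CC(OC)O[C@H]12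
F5 | step 6 | epoxy malonic acid (C1 dicarboxylic acid, C2 CH2OH, C2–C3 epoxide, C4–OH, 2-methoxytetrahydrofuran at C5–C6) | OC(=O)C1(C(=O)O)[C@@]2(CO)O[C@H]2[C@@H](O)[C@@H]2CC(OC)O[C@H]12
F6 | step 11 | hydroxy Weinreb amide (C1 CON(OMe)Me, C2 CH2OH, C3 and C4 OSiEt3) | CON(C)C(=O)C1=C(CO)[C@@H](O[Si](CC)(CC)CC)[C@@H](O[Si](CC)(CC)CC)[C@@H]2CC(OC)O[C@H]12
F7 | step 11 | tris(silyl) amide (C2 CH2OSiEt3) | CON(C)C(=O)C1=C(CO[Si](CC)(CC)CC)[C@@H](O[Si](CC)(CC)CC)[C@@H](O[Si](CC)(CC)CC)[C@@H]2CC(OC)O[C@H]12
F8 | step 11 | free enal (C1 CHO, C2 CH2OSiEt3, C3 and C4 OSiEt3) | O=CC1=C(CO[Si](CC)(CC)CC)[C@@H](O[Si](CC)(CC)CC)[C@@H](O[Si](CC)(CC)CC)[C@@H]2CC(OC)O[C@H]12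
F9 | step 11 | tris(silyl) diene (C1 (E)-hept-1-enyl) | CCCCC/C=C/C1=C(CO[Si](CC)(CC)CC)[C@@H](O[Si](CC)(CC)CC)[C@@H](O[Si](CC)(CC)CC)[C@@H]2CC(OC)O[C@H]12
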